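## Structural features

The target has one carbocycle, ring A, a cyclohexene numbered C1 (CHOAc), C2 (CMe2), C3 (CH), C4(Me)=C5H, C6H2. C3 carries the exocyclic methylene C7, which is joined through an aryl ether oxygen to position 7 of a coumarin (benzene ring B fused to pyranone ring C). The two stereocentres, C1 (R) and C3 (R), are not adjacent: the quaternary C2 lies between them, and their substituents are 1,3-trans, which in the half-chair should mean an equatorial C1 oxygen and a pseudoaxial C7. C3 is the most crowded position, flanked by the quaternary C2 and the methyl-bearing alkene carbon C4. Fragile groups are the coumarin lactone (opened by hydroxide or alkoxide), the secondary acetate (base-labile) and the C4=C5 alkene, which can move into conjugation whenever C7 is at the aldehyde level because C3–H is then acidic. The real difficulty is to set C3 relative to a remote C1 across a quaternary carbon while fixing the trisubstituted alkene at C4=C5 and not at C3=C4. The key step exploits the ring bond C3–C4, which joins stereogenic C3 to sp2 carbon C4: an alkenyl–metal at C4 adding to a C3=C7 nitroalkene closes ring A, creates C3, keeps the alkene where the alkenyl group had it, and leaves C7 as a nitromethyl group, a masked hydroxymethyl.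

## Logic of the disconnections

24 to 23: the acyl C–O bond at C1 is cut. The base-labile acetate is thereby absent from every earlier step. The forward acylation must reach a hindered secondary alcohol next to C2 without touching the lactone.

23 to 22: the O–Si bond at C1 is cut. The C1 oxygen is carried as a silyl ether from step 3 to step 14. Its removal must spare the lactone, the aryl ether and the alkene, which calls for fluoride under non-basic conditions.

22 to 20 + 21: the C7–O aryl ether bond is cut. This removes rings B and C as commercial 21 and leaves a monocyclic C10 alcohol. The forward step must alkylate a phenol at a β-branched primary carbon under neutral conditions.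

20 to 19 to 17: no skeletal bond is cut; the heteroatom on C7 is changed from oxygen back to nitrogen. The nitro group is what makes C3 electrophilic in the ring closure. The forward conversions must keep the configuration of C3 and the position of the alkene although 19 is a β,γ-unsaturated aldehyde.

17 to 16: the ring bond C3–C4 is cut. Ring A opens to a chain, C3 disappears into a nitroalkene, and only C1 remains stereogenic. The forward step must close a six-membered ring, select one face of C3 and start from an alkenylboronate with boron cis to C6.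

16 to 12 + 13: the C3=C7 double bond is cut; C7 comes from 13. The forward nitroaldol must work on a neopentyl aldehyde and the dehydration must tolerate the boronate. The nitroalkene is made last because it is the most sensitive group.

12 to 11 to 9 + 10 to 8: the C4–B bond is traced to a C4–I bond and the C3 aldehyde to a methyl ester. The ester is an inert, non-enolisable placeholder for C3 and needs no protecting group. The forward borylation must retain the alkene geometry, and the hydride reduction is placed before boron is introduced.

8 to 7: the C4=C5 double bond is cut; C4 and its methyl group come from a two-carbon iodo ylide. The forward olefination must place iodine cis to C6.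

7 to 5 to 4 to 2: the C5 aldehyde is traced to a terminal alkene, and the C1–C6 bond is then cut as an allyl addition to an aldehyde. C1 is set here by the reagent. The forward step needs high facial selectivity on an α-quaternary aldehyde, and the carbinol must be silylated before ozonolysis.

2 to 1: an oxidation-state change only. 1 already holds C1, C2 with both methyl groups, and C3.

## Other disconnections considered

Alternative 1: Ring A is traced to a four-membered ketone.
- **Cut:** C1–C6 and, formally, the ring bond C2–C3, replaced by a temporary C2–C5 bond. The cyclohexenone (R)-3-{[(tert-butyldimethylsilyl)oxy]methyl}-2,2,4-trimethylcyclohex-4-en-1-one A5 would arise from the vinylcyclobutanone (R)-3-[(E)-4-(tert-butyldimethylsilyloxy)but-2-en-2-yl]-2,2-dimethylcyclobutan-1-one A4 by a 1,3-shift of C2 from C5 to C3.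
- **Forward key step:** N,N-dimethylisobutyramide A1 is converted by Tf2O and 2,4,6-collidine into the keteniminium triflate A2. A2 adds stepwise to the terminal alkene of (E)-tert-butyldimethyl[(3-methylpenta-2,4-dien-1-yl)oxy]silane A3 (C1 to C6, then C2 to the allyl cation at C5), and hydrolysis gives A4.
- **In its favour:** C1 and quaternary C2 come from a commodity amide, the regiochemistry follows from the polarity of the partners, and ring A with C7 attached would be reached in about three steps. On step economy and convergence this alternative is the better plan.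
- **Against it here:** the stereocentre created is C5, which later becomes sp2, so C3 depends wholly on chirality transfer in the 1,3-shift. Diradical or allyl-metal pathways do not guarantee that transfer. The allyl cation could also collapse at C3, or the keteniminium could attack the more electron-rich trisubstituted alkene. An enantioselective version needs a chiral amine in place of the dimethylamino group of A1. C1 must then be set by reduction of A5, where a pseudoaxial C7 shields the face a small hydride would need to use for the trans alcohol.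
- **Comparison:** both plans reach the same ring with C7 as a one-carbon handle. The chosen plan fixes C1 by a reagent before the ring exists and sets C3 in the bond-forming event; here both centres rest on steps whose sense the substrate does not secure. The plans are equal in that each depends on one step without direct precedent.

Alternative 2: No carbon–carbon bond of ring A is cut; the ring is taken from an arene.
- **Cut:** C1–O and, later, C2–CH3. 2,6-Dimethylbenzoic acid A6 would be reduced (Birch), the acid reduced and silylated to the prochiral diene tert-butyl[(2,6-dimethylcyclohexa-2,5-dien-1-yl)methoxy]diphenylsilane A7.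
- **Forward key step:** Shi epoxidation (fructose-derived ketone, KHSO5) of A7 must pick one of two enantiotopic alkenes and the face anti to C7. It would give the mono-epoxide tert-butyl{[1,3-dimethyl-7-oxabicyclo[4.1.0]hept-3-en-2-yl]methoxy}diphenylsilane A8. A methyl nucleophile must then open A8 at the tertiary C2 to give (1R,3R)-3-{[(tert-butyldiphenylsilyl)oxy]methyl}-2,2,4-trimethylcyclohex-4-en-1-ol A9. Acetylation, desilylation and etherification with 21 would finish.
- **In its favour:** it uses the hidden symmetry of the target (C2 and C4 both carry methyl and flank C3) and creates both stereocentres at once. C7 stays at the alcohol level, so the epimerisable aldehyde 19 never appears. About eight steps would suffice. On step economy and on the handling of C3 it is the better plan.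
- **Against it here:** the second methyl group must enter by opening a trisubstituted epoxide at its more hindered carbon. Cuprates would attack C1, and Lewis-acidic methylaluminium reagents invite hydride shift to a C1 ketone (Meinwald rearrangement) or elimination. The doubly allylic positions of A7 make the diene prone to aromatisation, and epoxidation of the second alkene must be stopped.
- **Comparison:** the chosen plan buys quaternary C2 ready-made and spends its effort on the C3–C4 bond; this plan gets the ring for nothing and spends its risk on C2. Its key step is a known reaction type and so on firmer ground than the chosen ring closure; the unsolved problem is shifted to the following step.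

Alternative 3: Substituents are added to a preformed six-membered ring.
- **Cut:** C2–CH3 and C3–C7.
- **Forward key step:** lithium dimethylcuprate A11 adds to the β-carbon (future C2) of (R)-4-[(tert-butyldimethylsilyl)oxy]-3-methylcyclohex-2-en-1-one A10. The enolate is trapped at the future C3 by formaldehyde A12, giving (2R,4R)-4-[(tert-butyldimethylsilyl)oxy]-2-(hydroxymethyl)-3,3-dimethylcyclohexan-1-one A13. The ketone carbon (future C4) would then become C4(Me)=C5 by protection of the primary alcohol, enol triflate formation towards C5 and methyl cross-coupling.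
- **In its favour:** every step is a known reaction type, the quaternary centre comes from a dependable conjugate addition, and C1 comes from an enantiopure enone. It meets the chosen route at an O-protected form of 20 in a comparable number of steps. On precedent it is the better plan; on length about equal.
- **Against it here:** the trans relation of C1 and C3 must come from kinetic attack on an enolate whose faces differ only through the remote C1 silyloxy group. In the saturated ketone the cis (diequatorial) isomer should be more stable, and C3 is epimerisable by enolisation or retro-aldol. Dehydration to the exocyclic enone is a further drain. γ-Silyloxy enones can lose the γ-oxygen with cuprates. The later enolisation must go to C5 and not C3.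
- **Comparison:** this plan builds substituents onto a ring; the chosen plan closes the ring around them. Its stereocontrol at C3 works against the thermodynamic preference of the intermediate. In the chosen plan the conformational bias of the closure and the catalyst point the same way, and 17 has no acidifying group next to C3.

Key step: step 10

Assumption: Ph-bod* (2,5-diphenylbicyclo[2.2.2]octa-2,5-diene) is used as the ligand antipode whose facial preference at C3 matches the chair-like bias of the tether.

Remark on the precursor: the C3 arm is carried as a non-enolisable methyl ester instead of a mono-protected 2,2-dimethylpropane-1,3-diol. This removes one protecting group and one step; the precursor 16 itself is (1E,4R,6E), with boron cis to C6.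

## Route

Step 1
Reactants: 1 methyl 3-hydroxy-2,2-dimethylpropanoate
Product: 2 methyl 2,2-dimethyl-3-oxopropanoate
Conditions: (COCl)2, DMSO, CH2Cl2, −78 °C; Et3N, −78 °C → rt
Reagents that add atoms: none
Why: Swern oxidation of a neopentyl primary alcohol; the aldehyde has no α-hydrogen, so it cannot enolise or self-condense, and over-oxidation is excluded; it is volatile and is carried on as a solution.

Step 2
Reactants: 2 methyl 2,2-dimethyl-3-oxopropanoate
Product: 4 methyl (3R)-3-hydroxy-2,2-dimethylhex-5-enoate, via diisopinocampheylborinate ester 3 (not isolated)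
Conditions: (+)-Ipc2BOMe, allylMgBr, Et2O, 0 °C → rt; 2, −78 °C; NaBO3·4H2O, THF/H2O, rt
Reagents that add atoms: allylmagnesium bromide C=CC[Mg]Br (allyl group, delivered as B-allyldiisopinocampheylborane)
Why: Brown allylation through a chair-like Zimmerman–Traxler transition state; the reagent of the (−)-α-pinene series is the antipode of the one that turns pivalaldehyde into the (S)-alcohol, so it should deliver allyl to the Re face of 2 and set C1 as (R); perborate cleaves 3 without the strong base that could cause retro-aldol or ester hydrolysis.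

Step 3
Reactants: 4 methyl (3R)-3-hydroxy-2,2-dimethylhex-5-enoate
Product: 5 methyl (3R)-3-[(tert-butyldimethylsilyl)oxy]-2,2-dimethylhex-5-enoate
Conditions: TBSOTf, 2,6-lutidine, CH2Cl2, 0 °C
Reagents that add atoms: tert-butyldimethylsilyl trifluoromethanesulfonate CC(C)(C)[Si](C)(C)OS(=O)(=O)C(F)(F)F
Why: silylation with the silyl triflate, needed because the carbinol is flanked by a quaternary carbon; the TBS ether should survive ylide, hydride, palladium, amine bases, aqueous KOH and buffered TiCl3 and is removed by fluoride at the end.

Step 4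
Reactants: 5 methyl (3R)-3-[(tert-butyldimethylsilyl)oxy]-2,2-dimethylhex-5-enoate
Product: 7 methyl (3R)-3-[(tert-butyldimethylsilyl)oxy]-2,2-dimethyl-5-oxopentanoate, via secondary ozonide 6 (not isolated)
Conditions: O3, CH2Cl2, −78 °C; PPh3, −78 °C → rt
Reagents that add atoms: ozone [O-][O+]=O
Why: ozonolysis of the monosubstituted alkene with reductive work-up; ester and silyl ether are inert, and the neutral conditions avoid β-elimination of the silyloxy group from 7.

Step 5
Reactants: 7 methyl (3R)-3-[(tert-butyldimethylsilyl)oxy]-2,2-dimethyl-5-oxopentanoate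
Product: 8 methyl (3R,5Z)-3-[(tert-butyldimethylsilyl)oxy]-6-iodo-2,2-dimethylhept-5-enoate
Conditions: EtPPh3I, n-BuLi, THF, 0 °C; I2, −78 °C; NaN(SiMe3)2, −20 °C; 7, −78 → −20 °C
Reagents that add atoms: ethyltriphenylphosphonium iodide CC[P+](c1ccccc1)(c1ccccc1)c1ccccc1.[I-]; iodine II
Why: Wittig olefination of Stork–Zhao type with the α-iodoethylidene ylide; the non-stabilised ylide should react through the cis-oxaphosphetane and give the Z iodide, iodine cis to C6; the quaternary ester cannot enolise.

Step 6
Reactants: 8 methyl (3R,5Z)-3-[(tert-butyldimethylsilyl)oxy]-6-iodo-2,2-dimethylhept-5-enoate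
Product: 9 (3R,5Z)-3-[(tert-butyldimethylsilyl)oxy]-6-iodo-2,2-dimethylhept-5-en-1-ol
Conditions: i-Bu2AlH, CH2Cl2, −78 → 0 °C; aq. potassium sodium tartrate
Reagents that add atoms: none
Why: hydride reduction of the ester to the primary alcohol; it is done at the iodide stage so that the aluminium hydride never meets a boronate, and alkenyl iodide and silyl ether are inert at this temperature.

Step 7
Reactants: 9 (3R,5Z)-3-[(tert-butyldimethylsilyl)oxy]-6-iodo-2,2-dimethylhept-5-en-1-ol; 10 bis(pinacolato)diboron
Product: 11 (3R,5E)-3-[(tert-butyldimethylsilyl)oxy]-2,2-dimethyl-6-(4,4,5,5-tetramethyl-1,3,2-dioxaborolan-2-yl)hept-5-en-1-ol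
Conditions: PdCl2(PPh3)2 (3 mol %), PPh3, KOPh, toluene, 50 °C
Reagents that add atoms: none
Why: Miyaura borylation: oxidative addition of zerovalent palladium into C–I with retention, phenoxide-assisted transmetallation from 10, reductive elimination; the weak base suppresses Suzuki coupling of product with iodide, and boron stays cis to C6 (the descriptor becomes E only because boron ranks below carbon).

Step 8
Reactants: 11 (3R,5E)-3-[(tert-butyldimethylsilyl)oxy]-2,2-dimethyl-6-(4,4,5,5-tetramethyl-1,3,2-dioxaborolan-2-yl)hept-5-en-1-ol
Product: 12 (3R,5E)-3-[(tert-butyldimethylsilyl)oxy]-2,2-dimethyl-6-(4,4,5,5-tetramethyl-1,3,2-dioxaborolan-2-yl)hept-5-enal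
Conditions: Dess–Martin periodinane, CH2Cl2, 0 °C → rt
Reagents that add atoms: none
Why: Dess–Martin oxidation under nearly neutral conditions; the aldehyde is non-enolisable, and the pinacol boronate and silyl ether do not react with the periodinane.

Step 9
Reactants: 12 (3R,5E)-3-[(tert-butyldimethylsilyl)oxy]-2,2-dimethyl-6-(4,4,5,5-tetramethyl-1,3,2-dioxaborolan-2-yl)hept-5-enal; 13 nitromethane
Product: 16 tert-butyldimethyl{[(1E,4R,6E)-3,3-dimethyl-1-nitro-7-(4,4,5,5-tetramethyl-1,3,2-dioxaborolan-2-yl)octa-1,6-dien-4-yl]oxy}silane, via nitro alcohol 14 (not isolated), via nitro mesylate 15 (not isolated)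
Conditions: 13 (co-solvent), 1,1,3,3-tetramethylguanidine (10 mol %), THF, 0 °C → rt; evaporate; MsCl, Et3N, CH2Cl2, −20 → 0 °C
Reagents that add atoms: none
Why: Henry reaction followed by E1cB elimination of the mesylate, which should give the more stable E nitroalkene; the quaternary C2 has no hydrogen, so the double bond cannot move out of conjugation, and the amine bases leave the boronate untouched.

Step 10
Reactants: 16 tert-butyldimethyl{[(1E,4R,6E)-3,3-dimethyl-1-nitro-7-(4,4,5,5-tetramethyl-1,3,2-dioxaborolan-2-yl)octa-1,6-dien-4-yl]oxy}silane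
Product: 17 tert-butyldimethyl{[(1R,3R)-2,2,4-trimethyl-3-(nitromethyl)cyclohex-4-en-1-yl]oxy}silane
Conditions: [RhCl(C2H4)2]2 (2.5 mol %), Ph-bod* (5.5 mol %, enantiomer chosen to match the tether), aq. KOH (20 mol %), 1,4-dioxane/H2O 10:1, 0.02 M, 40 °C
Reagents that add atoms: none
Why: Proposed new method: KOH turns the chloride precatalyst into a hydroxorhodium diene complex of monovalent rhodium, which transmetallates with the alkenylboronate to give an alkenylrhodium at C4 with retention of geometry; this inserts the tethered C3=C7 nitroalkene syn (C4 to C3, Rh to C7), and water protonates the rhodium nitronate, regenerating Rh–OH. The closest known reaction type is the intermolecular rhodium/chiral-diene-catalysed asymmetric conjugate addition of alkenylboron reagents to nitroalkenes (Hayashi–Miyaura type); delivery through a tether to a nitroalkene is the new element. Ring A closes in the 6-exo-trig mode with C7 left outside the ring. C3 is created by attack on its Re face (C7 > C2 > H), controlled jointly by the chiral diene and by the tether: insertion needs the Rh–C4 and C3=C7 bonds coplanar in a plane roughly perpendicular to the C4=C5 plane, which places C7 pseudoaxial, and the half-chair with the C1 silyloxy group equatorial then leads to the 1,3-trans product, whereas the cis product would need a syn-diaxial pair. The step needs cyclisation to win over protodeboronation and over intermolecular addition; the short tether, the dilution and the gem-dimethyl group at C2 should secure this. The C4=C5 alkene cannot migrate because C4 never becomes sp3, and boron cis to C6 is what lets C4 reach C3.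

Step 11
Reactants: 17 tert-butyldimethyl{[(1R,3R)-2,2,4-trimethyl-3-(nitromethyl)cyclohex-4-en-1-yl]oxy}silane
Product: 19 (1R,5R)-5-[(tert-butyldimethylsilyl)oxy]-2,6,6-trimethylcyclohex-2-ene-1-carbaldehyde, via sodium nitronate 18 (not isolated)
Conditions: NaOMe, MeOH, 0 °C; then aq. TiCl3, NH4OAc (pH 5–6), THF/H2O, 0 °C → rt
Reagents that add atoms: water O
Why: Nef reaction in its reductive form: TiCl3 (trivalent titanium) reduces nitronate 18 to the imine, which hydrolyses in the buffer; this avoids the strong acid of the classical procedure and oxidants that would attack the alkene, and the weakly acidic pH should limit enolisation of 19 at C3.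

Step 12
Reactants: 19 (1R,5R)-5-[(tert-butyldimethylsilyl)oxy]-2,6,6-trimethylcyclohex-2-ene-1-carbaldehyde
Product: 20 [(1R,5R)-5-[(tert-butyldimethylsilyl)oxy]-2,6,6-trimethylcyclohex-2-en-1-yl]methanol
Conditions: NaBH4, MeOH, 0 °C (crude 19 used at once)
Reagents that add atoms: none
Why: borohydride reduction of the aldehyde, which should be much faster than enolisation at 0 °C, so that C3 and the alkene position are retained; after this step C3 is no longer epimerisable.

Step 13
Reactants: 20 [(1R,5R)-5-[(tert-butyldimethylsilyl)oxy]-2,6,6-trimethylcyclohex-2-en-1-yl]methanol; 21 umbelliferone (7-hydroxy-2H-chromen-2-one)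
Product: 22 7-{[(1R,5R)-5-[(tert-butyldimethylsilyl)oxy]-2,6,6-trimethylcyclohex-2-en-1-yl]methoxy}-2H-chromen-2-one
Conditions: PPh3, DIAD, THF, 0 °C → rt
Reagents that add atoms: none
Why: Mitsunobu etherification; the phenol of 21 is acidic enough to protonate the betaine, displacement occurs at the primary, non-stereogenic C7, and the neutral conditions protect the lactone.

Step 14
Reactants: 22 7-{[(1R,5R)-5-[(tert-butyldimethylsilyl)oxy]-2,6,6-trimethylcyclohex-2-en-1-yl]methoxy}-2H-chromen-2-one
Product: 23 7-{[(1R,5R)-5-hydroxy-2,6,6-trimethylcyclohex-2-en-1-yl]methoxy}-2H-chromen-2-one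
Conditions: HF·pyridine, pyridine, THF, 0 °C → rt
Reagents that add atoms: none
Why: fluoride-mediated desilylation under non-basic conditions, so the coumarin lactone is not opened; aryl ether and trisubstituted alkene are stable to buffered HF.

Step 15
Reactants: 23 7-{[(1R,5R)-5-hydroxy-2,6,6-trimethylcyclohex-2-en-1-yl]methoxy}-2H-chromen-2-one
Product: 24 (1R,3R)-2,2,4-trimethyl-3-{[(2-oxo-2H-chromen-7-yl)oxy]methyl}cyclohex-4-en-1-yl acetate
Conditions: Ac2O, pyridine, DMAP (cat.), CH2Cl2, rt
Reagents that add atoms: acetic anhydride CC(=O)OC(C)=O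
Why: DMAP-catalysed acylation of the secondary alcohol; the C1–O bond is not broken, so the configuration of C1 is kept.

## Compound list

1 | methyl 3-hydroxy-2,2-dimethylpropanoate | COC(=O)C(C)(C)CO | starting material
2 | methyl 2,2-dimethyl-3-oxopropanoate | COC(=O)C(C)(C)C=O | intermediate
3 | methyl (3R)-3-[(diisopinocampheylboranyl)oxy]-2,2-dimethylhex-5-enoate, Ipc groups of the (−)-α-pinene series (not isolated) | COC(=O)C(C)(C)[C@@H](CC=C)OB([C@H]1C[C@H]2C[C@@H]([C@@H]1C)C2(C)C)[C@H]1C[C@H]2C[C@@H]([C@@H]1C)C2(C)C | intermediate
4 | methyl (3R)-3-hydroxy-2,2-dimethylhex-5-enoate | COC(=O)C(C)(C)[C@H](O)CC=C | intermediate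
5 | methyl (3R)-3-[(tert-butyldimethylsilyl)oxy]-2,2-dimethylhex-5-enoate | COC(=O)C(C)(C)[C@H](O[Si](C)(C)C(C)(C)C)CC=C | intermediate
6 | methyl (3R)-3-[(tert-butyldimethylsilyl)oxy]-2,2-dimethyl-4-(1,2,4-trioxolan-3-yl)butanoate, epimers at the trioxolane carbon (not isolated) | COC(=O)C(C)(C)[C@H](O[Si](C)(C)C(C)(C)C)CC1OCOO1 | intermediate
7 | methyl (3R)-3-[(tert-butyldimethylsilyl)oxy]-2,2-dimethyl-5-oxopentanoate | COC(=O)C(C)(C)[C@H](O[Si](C)(C)C(C)(C)C)CC=O | intermediate
8 | methyl (3R,5Z)-3-[(tert-butyldimethylsilyl)oxy]-6-iodo-2,2-dimethylhept-5-enoate | COC(=O)C(C)(C)[C@H](O[Si](C)(C)C(C)(C)C)C/C=C(/C)I | intermediate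
9 | (3R,5Z)-3-[(tert-butyldimethylsilyl)oxy]-6-iodo-2,2-dimethylhept-5-en-1-ol | OCC(C)(C)[C@H](O[Si](C)(C)C(C)(C)C)C/C=C(/C)I | intermediate
10 | bis(pinacolato)diboron | CC1(C)OB(OC1(C)C)B1OC(C)(C)C(C)(C)O1 | starting material
11 | (3R,5E)-3-[(tert-butyldimethylsilyl)oxy]-2,2-dimethyl-6-(4,4,5,5-tetramethyl-1,3,2-dioxaborolan-2-yl)hept-5-en-1-ol | OCC(C)(C)[C@H](O[Si](C)(C)C(C)(C)C)C/C=C(/C)B1OC(C)(C)C(C)(C)O1 | intermediate
12 | (3R,5E)-3-[(tert-butyldimethylsilyl)oxy]-2,2-dimethyl-6-(4,4,5,5-tetramethyl-1,3,2-dioxaborolan-2-yl)hept-5-enal | O=CC(C)(C)[C@H](O[Si](C)(C)C(C)(C)C)C/C=C(/C)B1OC(C)(C)C(C)(C)O1 | intermediate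
13 | nitromethane | C[N+](=O)[O-] | starting material
14 | (4R,6E)-4-[(tert-butyldimethylsilyl)oxy]-3,3-dimethyl-1-nitro-7-(4,4,5,5-tetramethyl-1,3,2-dioxaborolan-2-yl)oct-6-en-2-ol, epimers at C2 (not isolated) | [O-][N+](=O)CC(O)C(C)(C)[C@H](O[Si](C)(C)C(C)(C)C)C/C=C(/C)B1OC(C)(C)C(C)(C)O1 | intermediate
15 | methanesulfonate of 14 (not isolated) | [O-][N+](=O)CC(OS(C)(=O)=O)C(C)(C)[C@H](O[Si](C)(C)C(C)(C)C)C/C=C(/C)B1OC(C)(C)C(C)(C)O1 | intermediate
16 | tert-butyldimethyl{[(1E,4R,6E)-3,3-dimethyl-1-nitro-7-(4,4,5,5-tetramethyl-1,3,2-dioxaborolan-2-yl)octa-1,6-dien-4-yl]oxy}silane | CC(C)(C)[Si](C)(C)O[C@H](C/C=C(/C)B1OC(C)(C)C(C)(C)O1)C(C)(C)/C=C/[N+](=O)[O-] | intermediate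
17 | tert-butyldimethyl{[(1R,3R)-2,2,4-trimethyl-3-(nitromethyl)cyclohex-4-en-1-yl]oxy}silane | CC(C)(C)[Si](C)(C)O[C@@H]1CC=C(C)[C@@H](C[N+](=O)[O-])C1(C)C | intermediate
18 | sodium nitronate of 17 (not isolated) | CC(C)(C)[Si](C)(C)O[C@@H]1CC=C(C)[C@@H](C=[N+]([O-])[O-])C1(C)C.[Na+] | intermediate
19 | (1R,5R)-5-[(tert-butyldimethylsilyl)oxy]-2,6,6-trimethylcyclohex-2-ene-1-carbaldehyde | CC(C)(C)[Si](C)(C)O[C@@H]1CC=C(C)[C@@H](C=O)C1(C)C | intermediate
20 | [(1R,5R)-5-[(tert-butyldimethylsilyl)oxy]-2,6,6-trimethylcyclohex-2-en-1-yl]methanol | CC(C)(C)[Si](C)(C)O[C@@H]1CC=C(C)[C@@H](CO)C1(C)C | intermediate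
21 | umbelliferone (7-hydroxy-2H-chromen-2-one) | O=c1ccc2ccc(O)cc2o1 | starting material
22 | 7-{[(1R,5R)-5-[(tert-butyldimethylsilyl)oxy]-2,6,6-trimethylcyclohex-2-en-1-yl]methoxy}-2H-chromen-2-one | CC(C)(C)[Si](C)(C)O[C@@H]1CC=C(C)[C@@H](COc2ccc3ccc(=O)oc3c2)C1(C)C | intermediate
23 | 7-{[(1R,5R)-5-hydroxy-2,6,6-trimethylcyclohex-2-en-1-yl]methoxy}-2H-chromen-2-one | O[C@@H]1CC=C(C)[C@@H](COc2ccc3ccc(=O)oc3c2)C1(C)C | intermediate
24 | (1R,3R)-2,2,4-trimethyl-3-{[(2-oxo-2H-chromen-7-yl)oxy]methyl}cyclohex-4-en-1-yl acetate | CC(=O)O[C@@H]1CC=C(C)[C@@H](COc2ccc3ccc(=O)oc3c2)C1(C)C | target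

## Step count and least certain steps

Total step count: 15. Longest linear sequence: 15 steps (1 to 24); 10, 13 and 21 are purchased and enter in single steps.

Step 10 (key step, the only step without precedent on its substrate class).
- **What may go wrong:** protodeboronation of the alkenylrhodium before it inserts into C3, which is hindered by the adjacent quaternary C2; hydroxide-induced degradation of the nitroalkene; intermolecular addition; or weak control by ligand and tether that lowers the facial selectivity at C3.
- **Fallback (known reactions only):** C3 is set by an intermolecular conjugate addition and ring A is closed by metathesis at C4=C5. It sets out from 5. Reduction with i-Bu2AlH should give (3R)-3-[(tert-butyldimethylsilyl)oxy]-2,2-dimethylhex-5-en-1-ol F1, and Dess–Martin oxidation the aldehyde (3R)-3-[(tert-butyldimethylsilyl)oxy]-2,2-dimethylhex-5-enal F2. The nitroaldol and mesylation conditions of step 9 with 13 should lead, through (4R)-4-[(tert-butyldimethylsilyl)oxy]-3,3-dimethyl-1-nitrohept-6-en-2-ol F3 and the methanesulfonate of F3 F4, to tert-butyl{[(1E,4R)-3,3-dimethyl-1-nitrohepta-1,6-dien-4-yl]oxy}dimethylsilane F5. Intermolecular rhodium/chiral-diene-catalysed addition of isopropenylboronic acid pinacol ester ([RhCl(C2H4)2]2, Ph-bod*, aq. KOH, dioxane) to F5 would give tert-butyl{[(4R,6R)-5,5,7-trimethyl-6-(nitromethyl)octa-1,7-dien-4-yl]oxy}dimethylsilane F6. Ring-closing metathesis of F6 with the second-generation Grubbs catalyst, RuCl2(H2IMes)(PCy3)(=CHPh), in CH2Cl2 at 40 °C would release ethene and come back to the route at 17.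

Step 5.
- **What may go wrong:** erosion of the Z selectivity, low conversion through decomposition of the iodo ylide, or β-elimination of the silyloxy group from 7 under the basic conditions.
- **Fallback:** it sets out from 7. Dibromo-olefination (CBr4, PPh3, CH2Cl2, 0 °C; first stage of the Corey–Fuchs sequence) should give methyl (3R)-6,6-dibromo-3-[(tert-butyldimethylsilyl)oxy]-2,2-dimethylhex-5-enoate F7. Negishi coupling with MeZnCl and Pd(P(t-Bu)3)2, which replaces the bromine trans to the chain first, would give methyl (3R,5Z)-6-bromo-3-[(tert-butyldimethylsilyl)oxy]-2,2-dimethylhept-5-enoate F8. Reduction with i-Bu2AlH gives (3R,5Z)-6-bromo-3-[(tert-butyldimethylsilyl)oxy]-2,2-dimethylhept-5-en-1-ol F9. Miyaura borylation of F9 with 10 (Pd(dppf)Cl2, KOAc, 1,4-dioxane, 80 °C) comes back to the route at 11.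

Step 11.
- **What may go wrong:** incomplete nitronate formation at the hindered site, and epimerisation at C3 or migration of the C4=C5 alkene into conjugation while the aldehyde is set free.
- **Fallback:** it sets out from 17 and never passes through an aldehyde. Oxidative conversion of the primary nitro group with NaNO2 and AcOH in DMSO at 35 °C should give (1R,5R)-5-[(tert-butyldimethylsilyl)oxy]-2,6,6-trimethylcyclohex-2-ene-1-carboxylic acid F10. Reduction with LiAlH4 in THF at 0 °C comes back to the route at 20.

Step 13.
- **What may go wrong:** slow displacement at the β-branched C7, so that the activated alcohol is consumed by the reduced azodicarboxylate instead of the phenoxide.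
- **Fallback:** it sets out from 20 and replaces the redox condensation by a two-stage substitution. MsCl and Et3N in CH2Cl2 give [(1R,5R)-5-[(tert-butyldimethylsilyl)oxy]-2,6,6-trimethylcyclohex-2-en-1-yl]methyl methanesulfonate F11. Displacement with 21 and Cs2CO3 in DMF at 70 °C comes back to the route at 22.

## Further compounds

F1 | step 10 | (3R)-3-[(tert-butyldimethylsilyl)oxy]-2,2-dimethylhex-5-en-1-ol | OCC(C)(C)[C@H](O[Si](C)(C)C(C)(C)C)CC=C
F2 | step 10 | (3R)-3-[(tert-butyldimethylsilyl)oxy]-2,2-dimethylhex-5-enal | O=CC(C)(C)[C@H](O[Si](C)(C)C(C)(C)C)CC=C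
F3 | step 10 | (4R)-4-[(tert-butyldimethylsilyl)oxy]-3,3-dimethyl-1-nitrohept-6-en-2-ol, epimers at C2 | [O-][N+](=O)CC(O)C(C)(C)[C@H](O[Si](C)(C)C(C)(C)C)CC=C
F4 | step 10 | methanesulfonate of F3 | [O-][N+](=O)CC(OS(C)(=O)=O)C(C)(C)[C@H](O[Si](C)(C)C(C)(C)C)CC=C
F5 | step 10 | tert-butyl{[(1E,4R)-3,3-dimethyl-1-nitrohepta-1,6-dien-4-yl]oxy}dimethylsilane | C=CC[C@@H](O[Si](C)(C)C(C)(C)C)C(C)(C)/C=C/[N+](=O)[O-]
F6 | step 10 | tert-butyl{[(4R,6R)-5,5,7-trimethyl-6-(nitromethyl)octa-1,7-dien-4-yl]oxy}dimethylsilane | C=CC[C@@H](O[Si](C)(C)C(C)(C)C)C(C)(C)[C@H](C[N+](=O)[O-])C(C)=C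
F7 | step 5 | methyl (3R)-6,6-dibromo-3-[(tert-butyldimethylsilyl)oxy]-2,2-dimethylhex-5-enoate | COC(=O)C(C)(C)[C@H](O[Si](C)(C)C(C)(C)C)CC=C(Br)Br
F8 | step 5 | methyl (3R,5Z)-6-bromo-3-[(tert-butyldimethylsilyl)oxy]-2,2-dimethylhept-5-enoate | COC(=O)C(C)(C)[C@H](O[Si](C)(C)C(C)(C)C)C/C=C(/C)Br
F9 | step 5 | (3R,5Z)-6-bromo-3-[(tert-butyldimethylsilyl)oxy]-2,2-dimethylhept-5-en-1-ol | OCC(C)(C)[C@H](O[Si](C)(C)C(C)(C)C)C/C=C(/C)Br
F10 | step 11 | (1R,5R)-5-[(tert-butyldimethylsilyl)oxy]-2,6,6-trimethylcyclohex-2-ene-1-carboxylic acid | CC(C)(C)[Si](C)(C)O[C@@H]1CC=C(C)[C@@H](C(=O)O)C1(C)C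
F11 | step 13 | [(1R,5R)-5-[(tert-butyldimethylsilyl)oxy]-2,6,6-trimethylcyclohex-2-en-1-yl]methyl methanesulfonate | CC(C)(C)[Si](C)(C)O[C@@H]1CC=C(C)[C@@H](COS(C)(=O)=O)C1(C)C
A1 | alternative 1 | N,N-dimethylisobutyramide | CC(C)C(=O)N(C)C
A2 | alternative 1 | N,N-dimethyl-2-methylprop-1-en-1-ylideneammonium trifluoromethanesulfonate (keteniminium triflate) | CC(C)=C=[N+](C)C.[O-]S(=O)(=O)C(F)(F)F
A3 | alternative 1 | (E)-tert-butyldimethyl[(3-methylpenta-2,4-dien-1-yl)oxy]silane | C=C/C(C)=C/CO[Si](C)(C)C(C)(C)C
A4 | alternative 1 | (R)-3-[(E)-4-(tert-butyldimethylsilyloxy)but-2-en-2-yl]-2,2-dimethylcyclobutan-1-one | O=C1C[C@@H](C1(C)C)/C(C)=C/CO[Si](C)(C)C(C)(C)C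
A5 | alternative 1 | (R)-3-{[(tert-butyldimethylsilyl)oxy]methyl}-2,2,4-trimethylcyclohex-4-en-1-one | O=C1CC=C(C)[C@@H](CO[Si](C)(C)C(C)(C)C)C1(C)C
A6 | alternative 2 | 2,6-dimethylbenzoic acid | Cc1cccc(C)c1C(=O)O
A7 | alternative 2 | tert-butyl[(2,6-dimethylcyclohexa-2,5-dien-1-yl)methoxy]diphenylsilane | CC1=CCC=C(C)C1CO[Si](C(C)(C)C)(c1ccccc1)c1ccccc1
A8 | alternative 2 | tert-butyl{[1,3-dimethyl-7-oxabicyclo[4.1.0]hept-3-en-2-yl]methoxy}diphenylsilane, oxirane anti to the silyloxymethyl group | C[C@@]12O[C@@H]1CC=C(C)[C@H]2CO[Si](C(C)(C)C)(c1ccccc1)c1ccccc1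
A9 | alternative 2 | (1R,3R)-3-{[(tert-butyldiphenylsilyl)oxy]methyl}-2,2,4-trimethylcyclohex-4-en-1-ol | O[C@@H]1CC=C(C)[C@@H](CO[Si](C(C)(C)C)(c2ccccc2)c2ccccc2)C1(C)C
A10 | alternative 3 | (R)-4-[(tert-butyldimethylsilyl)oxy]-3-methylcyclohex-2-en-1-one | CC(C)(C)[Si](C)(C)O[C@@H]1CCC(=O)C=C1C
A11 | alternative 3 | lithium dimethylcuprate | [Li+].C[Cu-]C
A12 | alternative 3 | formaldehyde | C=O
A13 | alternative 3 | (2R,4R)-4-[(tert-butyldimethylsilyl)oxy]-2-(hydroxymethyl)-3,3-dimethylcyclohexan-1-one | CC(C)(C)[Si](C)(C)O[C@@H]1CCC(=O)[C@@H](CO)C1(C)C
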